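**Two paces.** Between 2.50 min and 5.00 min, Sunday's D climbs by 0.130 min⁻¹ of the charge against Saturday's 0.0672 min⁻¹, a ratio of 1.93, smaller than the 2.24 in L.

| flask | Q | G | L | remark | time |
|---|---|---|---|---|---|
| Saturday's | 0.050 M | 8 mM (held) | 0.67 mol% | run made earlier |  |
| Sunday's | 0.050 M | 8 mM (held) | 1.5 mol% | run made earlier |  |
| flask | 0.050 M | 8.0 mM (held) | 1 mol% |  | 5.0 min |

| run | time / min | D / % | Q / % |
|---|---|---|---|
| Saturday's | 0.333 | 1.5 | 98.0 |
| Saturday's | 1.00 | 5.2 | 94.1 |
| Saturday's | 2.00 | 12.5 | 87.1 |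
| Saturday's | 2.50 | 16.0 | 83.6 |
| Saturday's | 4.00 | 26.2 | 73.3 |
| Saturday's | 5.00 | 32.8 | 67.1 |
| Sunday's | 0.333 | 2.3 | 96.5 |
| Sunday's | 1.00 | 11.0 | 87.4 |
| Sunday's | 2.00 | 24.7 | 74.0 |
| Sunday's | 2.50 | 31.7 | 67.2 |
| Sunday's | 4.00 | 51.9 | 47.3 |
| Sunday's | 5.00 | 64.3 | 35.2 |

(standard deviation of a reading: 0.3 percentage points)

- D at 5.0 min, in percent of the Q charged
- concentration of Z in solution at 5.0 min, in percent of saturation

**Charge time.** The inverse of such a pace is the charge time, the minutes that pace needs for one whole charge. I split it into a part inversely proportional to L, which the two runs put at 8.73 min for 1 mol%, and a constant part, read as G's crossing: the gas time 1.85 min.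

**Going round.** With Z taken as full, the flask's pace is 0.115 min⁻¹, which leaves Z short by 21.2%. With pace proportional to Z, that shortfall goes back in and slows the pace, and the round closes at a charge time of 10.6 min, with Z at 82.5% of saturation.

**The curve.** My line for the flask's D starts flat up to a knee at 0.0940 min, the mean read from both runs, then runs straight. With Q and D together taken as near the whole charge, that line crosses Q's at 5.39 min, later than 5.0 min. So at 5.0 min my line puts the flask's D at 46.4%, short of the whole charge.

**Result.** The forecast gives 45.7% and 85%, not my 46.4% and 82.5%, saying the lagging rate “points to gas transfer partly limiting”. The flask gives 46.7% and 74.8%, so Z lies 7.7 percentage points below my reckoning.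

    E → J (k = 8.24 s⁻¹)
    Z + X ⇌ E (K = 2600 M⁻¹, k = 95.0 M⁻¹ s⁻¹)
    J → L + D (k = 0.318 s⁻¹)
    G ⇌ Z, rate k4*(csat - [Z]) (kL = 0.0387 s⁻¹)
    Q + L ⇌ X (K = 85.0 M⁻¹, k = 58.3 M⁻¹ s⁻¹)

**Resting state.** In the flask, J's half-life by its step to L + D alone is 2.2 s, longer than the relaxation half-life of 0.312 s between Q + L and X, both ways together, at 5.00 min. At 5.00 min, J, the main resting state, holds 48.6% of the catalyst, against 27.3% in X, 22.3% in L and 1.87% in E.

**Second flask.** For a neighbour with 1.7 mol% of L, my reckoning keeps the gas time and gets a charge time of 6.98 min, which puts D at 70.3%. Computed, that neighbour holds 69.8% of D.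

(The runs come from a simulation for an exercise; noise was put on by code.)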